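**Retrosynthetic overview**

1. The target is epiguibourtinidol-(4β→8)-epicatechin: upper unit (rings A, B, C) 2R,3R,4R with a 2,3-cis-3,4-trans pyran ring C, lower unit (−)-epicatechin. The end game is removal of one acetate and hydrogenolysis of six benzyl ethers.
2. Key disconnection, made in one operation: the interflavan C4–C8 bond (Friedel–Crafts) and the C4–C4a bond of the upper ring C. Ring C is traced back to a cis-2-aryl-2,3-dihydrobenzofuran-3-carbaldehyde: the formyl carbon becomes C4 and ring A shifts from C3 to C4, so the five-membered O-ring expands to the six-membered ring C.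
3. Enabling feature: in the upper unit the ring-A carbon C4a is para to O7 and ortho to O1, so it is a strongly bridging and migrating aryl carbon. C3 carries oxygen next to the benzylic C4, so an acetoxy group on C4 can hop to C3 through a dioxolanylium ion and leave C4 as a benzylic cation for C8 of the epicatechin ring A.
4. The dihydrobenzofuran comes from an intramolecular rhodium-carbenoid C–H insertion of an aryl diazoacetate, which sets C2 and the cis relationship. The diazo ester is assembled from 3-(benzyloxy)phenol, 4-(benzyloxy)benzyl chloride and ethyl diazoacetate.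
5. Ring order: rings A and B are bought; the five-membered O-ring forms in step 4; it expands to ring C, with union to the lower unit, in step 8; the lower-unit rings come intact from (−)-epicatechin.

Key step: step 8

Remark: the sense of induction of the rhodium catalyst in step 4 is assumed; if it proves opposite, the other antipode of the catalyst is used.

**Step 1**
Reactants: 1 3-(benzyloxy)phenol
Product: 2 5-(benzyloxy)-2-iodophenol
Conditions: I2, NaHCO3, THF/H2O, 0 °C to rt
Reagents that add atoms: iodine, SMILES II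
Why: Electrophilic aromatic iodination of the phenolate should go to the unhindered position ortho to OH and para to OBn, which puts iodine on the future ring-A carbon C4a.

**Step 2**
Reactants: 2 5-(benzyloxy)-2-iodophenol; 3 4-(benzyloxy)benzyl chloride
Product: 4 4-(benzyloxy)-2-{[4-(benzyloxy)benzyl]oxy}-1-iodobenzene
Conditions: K2CO3, KI (cat.), DMF, 50 °C
Reagents that add atoms: none
Why: Williamson ether synthesis (SN2 of the phenoxide on a benzylic chloride) installs the O–CH2–aryl unit whose CH2 becomes C2 carrying ring B.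

**Step 3**
Reactants: 4 4-(benzyloxy)-2-{[4-(benzyloxy)benzyl]oxy}-1-iodobenzene; 5 ethyl diazoacetate
Product: 6 ethyl 2-[4-(benzyloxy)-2-{[4-(benzyloxy)benzyl]oxy}phenyl]-2-diazoacetate
Conditions: Pd(PPh3)4 (5 mol %), Ag2CO3 (0.5 equiv), Et3N, toluene, rt
Reagents that add atoms: none
Why: Palladium-catalysed cross-coupling of an aryl iodide with the C–H bond of an acceptor diazo compound (diazo group retained) should give the donor/acceptor diazo ester directly, with Ag2CO3 as iodide scavenger and base.

**Step 4**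
Reactants: 6 ethyl 2-[4-(benzyloxy)-2-{[4-(benzyloxy)benzyl]oxy}phenyl]-2-diazoacetate
Product: 7 ethyl (2S,3R)-6-(benzyloxy)-2-[4-(benzyloxy)phenyl]-2,3-dihydrobenzofuran-3-carboxylate (2,3-cis)
Conditions: Rh2(R-PTTL)4 (1 mol %; PTTL = N-phthaloyl-tert-leucinate), toluene, −78 °C
Reagents that add atoms: none
Why: Intramolecular rhodium-carbenoid C–H insertion (1,5-insertion into the ether-activated benzylic C–H) should give the cis-dihydrobenzofuran; C2 and the cis relationship are set by the chiral dirhodium carboxylate in the concerted insertion.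

**Step 5**
Reactants: 7 ethyl (2S,3R)-6-(benzyloxy)-2-[4-(benzyloxy)phenyl]-2,3-dihydrobenzofuran-3-carboxylate
Product: 8 [(2S,3S)-6-(benzyloxy)-2-[4-(benzyloxy)phenyl]-2,3-dihydrobenzofuran-3-yl]methanol (2,3-cis)
Conditions: i-Bu2AlH (3 equiv), CH2Cl2, −78 to −40 °C; aqueous Rochelle salt
Reagents that add atoms: none
Why: Hydride reduction of the ester with a non-basic aluminium hydride at low temperature should leave the epimerisable C3, and hence the cis relationship, untouched.

**Step 6**
Reactants: 8 [(2S,3S)-6-(benzyloxy)-2-[4-(benzyloxy)phenyl]-2,3-dihydrobenzofuran-3-yl]methanol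
Product: 9 (2S,3R)-6-(benzyloxy)-2-[4-(benzyloxy)phenyl]-2,3-dihydrobenzofuran-3-carbaldehyde (2,3-cis)
Conditions: Dess–Martin periodinane, NaHCO3, CH2Cl2, 0 °C; crude product used at once
Reagents that add atoms: none
Why: Dess–Martin oxidation under buffered, non-basic conditions should give the α-aryl aldehyde without enolisation, so that the cis configuration is carried into step 8.

**Step 7**
Reactants: 10 (−)-epicatechin
Product: 11 5,7,3',4'-tetra-O-benzyl-(−)-epicatechin
Conditions: BnBr (4.2 equiv), K2CO3, DMF, −10 °C to rt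
Reagents that add atoms: benzyl bromide, SMILES BrCc1ccccc1
Why: Fourfold Williamson benzylation of the phenolic hydroxyls under carbonate conditions should leave the secondary 3-OH free and the two stereocentres untouched.

**Step 8**
Reactants: 9 (2S,3R)-6-(benzyloxy)-2-[4-(benzyloxy)phenyl]-2,3-dihydrobenzofuran-3-carbaldehyde; 11 5,7,3',4'-tetra-O-benzyl-(−)-epicatechin
Product: 15 3-O-acetyl-7,4'-di-O-benzyl-epiguibourtinidol-(4β→8)-5,7,3',4'-tetra-O-benzyl-epicatechin, via gem-diacetate 12 (not isolated), via phenonium ion 13 (not isolated), via acetoxonium ion 14 (not isolated)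
Conditions: Ac2O (1.05 equiv), TMSOTf (0.3 equiv), CH2Cl2, −78 °C; then 11 (3 equiv), −78 to −40 °C; Et3N quench
Reagents that add atoms: acetic anhydride, SMILES CC(=O)OC(C)=O
Why: Proposed new method: TMSOTf and Ac2O should convert the aldehyde into gem-diacetate 12 and ionise it to an acyloxycarbenium ion at the former formyl carbon (future C4); the ring-A carbon bonded to C3 (para to the 7-benzyloxy group, ortho to O1) bridges to it (phenonium ion 13), the remaining C4 acetoxy group opens the bridge at C3 from the rear to give dioxolanylium ion 14, and 14, a masked C4 benzylic cation, is then attacked at C4 by C8 of 11 in a Friedel–Crafts reaction. The closest known reaction types are the aryl-assisted (phenonium) solvolytic ring expansion of benzo-fused cycloalkylmethyl sulfonates, the acid-promoted aryl shift to an activated aldehyde carbon (aldehyde–ketone rearrangement), neighbouring acyloxy participation and the Lewis-acid condensation of 3-acyloxy-4-oxyflavans with flavan-3-ol nucleophiles; new is their merger, triggered from an acylal. Ring C closes by ring expansion, that is 3-exo ipso attack of ring A on the cationic carbon followed by cleavage of the old C3–aryl bond (a net 1,2-aryl shift that inserts C4 between C3 and C4a), and the transient dioxolanylium ring closes by 5-exo attack of the acetoxy carbonyl oxygen on C3. C2 is not touched; C3 is set by inversion, the oxygen entering anti to the departing aryl group, which from the cis aldehyde gives the 2,3-cis arrangement; C4 is set by attack of 11 anti to the C3 acyloxy (dioxolanylium) oxygen, giving 3,4-trans (4β). The step needs aryl participation to outrun enolisation of the cation (loss of the cis relationship or aromatisation to the benzofuran) and hydride shift, which the doubly oxygen-activated ipso carbon, the fast intramolecular acetoxy capture and the low temperature should secure, and it needs 11 to meet only the C4 cation, which is why 11 is added after the rearrangement. C8 rather than C6 of 11 should react because C8 is the less hindered, more nucleophilic position and 11 is used in excess.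

**Step 9**
Reactants: 15 3-O-acetyl-7,4'-di-O-benzyl-epiguibourtinidol-(4β→8)-5,7,3',4'-tetra-O-benzyl-epicatechin
Product: 16 7,4'-di-O-benzyl-epiguibourtinidol-(4β→8)-5,7,3',4'-tetra-O-benzyl-epicatechin
Conditions: K2CO3 (0.2 equiv), MeOH/THF, rt
Reagents that add atoms: none
Why: Zemplén-type transesterification should remove the 3-O-acetyl group at the perbenzylated stage, where no phenol is free and the flavan stereocentres are not base-labile.

**Step 10**
Reactants: 16 7,4'-di-O-benzyl-epiguibourtinidol-(4β→8)-5,7,3',4'-tetra-O-benzyl-epicatechin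
Product: 17 epiguibourtinidol-(4β→8)-epicatechin (target)
Conditions: H2 (1 atm), Pd(OH)2/C, THF/MeOH/H2O, rt; filtration and lyophilisation
Reagents that add atoms: none
Why: Hydrogenolysis of the six benzyl ethers over Pd(OH)2/C under neutral conditions should leave the benzylic C2–O1 and C4–aryl bonds of the 4-arylflavan-3-ol intact.

**Compound list**

1 | 3-(benzyloxy)phenol | Oc1cccc(OCc2ccccc2)c1 | starting material
2 | 5-(benzyloxy)-2-iodophenol | Oc1cc(OCc2ccccc2)ccc1I | intermediate
3 | 4-(benzyloxy)benzyl chloride | ClCc1ccc(OCc2ccccc2)cc1 | starting material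
4 | 4-(benzyloxy)-2-{[4-(benzyloxy)benzyl]oxy}-1-iodobenzene | Ic1ccc(OCc2ccccc2)cc1OCc1ccc(OCc2ccccc2)cc1 | intermediate
5 | ethyl diazoacetate | CCOC(=O)C=[N+]=[N-] | starting material
6 | ethyl 2-[4-(benzyloxy)-2-{[4-(benzyloxy)benzyl]oxy}phenyl]-2-diazoacetate | CCOC(=O)C(=[N+]=[N-])c1ccc(OCc2ccccc2)cc1OCc1ccc(OCc2ccccc2)cc1 | intermediate
7 | ethyl (2S,3R)-6-(benzyloxy)-2-[4-(benzyloxy)phenyl]-2,3-dihydrobenzofuran-3-carboxylate (cis) | CCOC(=O)[C@@H]1c2ccc(OCc3ccccc3)cc2O[C@@H]1c1ccc(OCc2ccccc2)cc1 | intermediate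
8 | [(2S,3S)-6-(benzyloxy)-2-[4-(benzyloxy)phenyl]-2,3-dihydrobenzofuran-3-yl]methanol (cis) | OC[C@@H]1c2ccc(OCc3ccccc3)cc2O[C@@H]1c1ccc(OCc2ccccc2)cc1 | intermediate
9 | (2S,3R)-6-(benzyloxy)-2-[4-(benzyloxy)phenyl]-2,3-dihydrobenzofuran-3-carbaldehyde (cis) | O=C[C@@H]1c2ccc(OCc3ccccc3)cc2O[C@@H]1c1ccc(OCc2ccccc2)cc1 | intermediate
10 | (−)-epicatechin | O[C@@H]1Cc2c(O)cc(O)cc2O[C@@H]1c1ccc(O)c(O)c1 | starting material
11 | 5,7,3',4'-tetra-O-benzyl-(−)-epicatechin | O[C@@H]1Cc2c(OCc3ccccc3)cc(OCc3ccccc3)cc2O[C@@H]1c1ccc(OCc2ccccc2)c(OCc2ccccc2)c1 | intermediate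
12 | gem-diacetate of 9: [(2S,3R)-6-(benzyloxy)-2-[4-(benzyloxy)phenyl]-2,3-dihydrobenzofuran-3-yl]methylene diacetate | CC(=O)OC(OC(C)=O)[C@@H]1c2ccc(OCc3ccccc3)cc2O[C@@H]1c1ccc(OCc2ccccc2)cc1 | intermediate
13 | phenonium ion: spiro-cyclopropane arenium ion in which ring A bridges C3 and the acetoxy-bearing future C4 (C4 epimers) | CC(=O)OC1[C@H]2[C@@H](c4ccc(OCc5ccccc5)cc4)OC3=CC(=[O+]Cc4ccccc4)C=C[C@]123 | intermediate
14 | acetoxonium ion: 2-methyl-1,3-dioxolan-2-ylium cis-fused across C3–C4 of 7-(benzyloxy)-2-[4-(benzyloxy)phenyl]chroman (2,3-cis) | CC1=[O+][C@@H]2c3ccc(OCc4ccccc4)cc3O[C@H](c3ccc(OCc4ccccc4)cc3)[C@@H]2O1 | intermediate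
15 | 3-O-acetyl-7,4'-di-O-benzyl-epiguibourtinidol-(4β→8)-5,7,3',4'-tetra-O-benzyl-epicatechin | O(Cc1ccccc1)c1ccc([C@H]2Oc3cc(OCc4ccccc4)ccc3[C@H](c3c(OCc4ccccc4)cc(OCc4ccccc4)c4c3O[C@H](c3ccc(OCc5ccccc5)c(OCc5ccccc5)c3)[C@H](O)C4)[C@H]2OC(C)=O)cc1 | intermediate
16 | 7,4'-di-O-benzyl-epiguibourtinidol-(4β→8)-5,7,3',4'-tetra-O-benzyl-epicatechin | O(Cc1ccccc1)c1ccc([C@H]2Oc3cc(OCc4ccccc4)ccc3[C@H](c3c(OCc4ccccc4)cc(OCc4ccccc4)c4c3O[C@H](c3ccc(OCc5ccccc5)c(OCc5ccccc5)c3)[C@H](O)C4)[C@H]2O)cc1 | intermediate
17 | epiguibourtinidol-(4β→8)-epicatechin, (2R,3R)-2-(3,4-dihydroxyphenyl)-8-[(2R,3R,4R)-3,7-dihydroxy-2-(4-hydroxyphenyl)chroman-4-yl]chroman-3,5,7-triol | Oc1ccc([C@H]2Oc3cc(O)ccc3[C@H](c3c(O)cc(O)c4c3O[C@H](c3ccc(O)c(O)c3)[C@H](O)C4)[C@H]2O)cc1 | target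

**Step count and risks**

Total step count: 10. Longest linear sequence: 9 steps (steps 1–6, 8, 9, 10).

Steps most likely to fail:

1. Step 8 (proposed new method). What may go wrong: enolisation of the aldehyde or of the acyloxycarbenium ion before aryl bridging, which would erase the cis relationship or aromatise the ring to a benzofuran; hydride shift within the bridged ion; capture of the cation at the wrong carbon. The fallback uses known chemistry, sets out from 8 and comes back at 15.
   - Alcohol 8 is mesylated (MsCl, Et3N, CH2Cl2, 0 °C) to [(2S,3S)-6-(benzyloxy)-2-[4-(benzyloxy)phenyl]-2,3-dihydrobenzofuran-3-yl]methyl methanesulfonate F1.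
   - Buffered acetolysis (KOAc, AcOH, 50–60 °C) then performs the same 1,2-aryl shift as an ordinary aryl-assisted solvolysis of a primary sulfonate, the phenonium ion being opened by acetate at C3, and should give 3-O-acetyl-7,4'-di-O-benzyl-epiguibourtinidol F2.
   - DDQ oxidation at C4 in the presence of 2-ethoxyethanol (CH2Cl2, rt) should give 3-O-acetyl-7,4'-di-O-benzyl-4β-(2-ethoxyethoxy)epiguibourtinidol F3.
   - TMSOTf-promoted condensation of F3 with 11 (CH2Cl2, −78 to −40 °C) returns to 15.

2. Step 6. What may go wrong: epimerisation at C3 of the α-aryl aldehyde (cis to trans) during oxidation or handling, which would carry the 2,3-trans series into step 8. The fallback avoids the free aldehyde, sets out from 7 and comes back at 12. One-pot reductive acetylation of ester 7 (i-Bu2AlH, CH2Cl2, −78 °C; then Ac2O, pyridine, DMAP) should give [(2S,3R)-6-(benzyloxy)-2-[4-(benzyloxy)phenyl]-2,3-dihydrobenzofuran-3-yl](ethoxy)methyl acetate F4. Under the Ac2O/TMSOTf conditions of step 8, F4 should exchange its ethoxy group for acetoxy and so enter the route as 12.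

3. Step 3. What may go wrong: slow oxidative addition at the hindered, electron-rich aryl iodide and competing decomposition or dimerisation of the diazo ester on palladium. The fallback sets out from 4 and comes back at 6. Negishi-type α-arylation of 4 with the Reformatsky reagent BrZnCH2CO2Et (Pd(dba)2, XPhos, THF, rt) should give ethyl 2-[4-(benzyloxy)-2-{[4-(benzyloxy)benzyl]oxy}phenyl]acetate F5. Regitz diazo transfer (p-acetamidobenzenesulfonyl azide, DBU, MeCN, 0 °C to rt) then gives 6.

**Further compounds**

F1 | step 8 | [(2S,3S)-6-(benzyloxy)-2-[4-(benzyloxy)phenyl]-2,3-dihydrobenzofuran-3-yl]methyl methanesulfonate | CS(=O)(=O)OC[C@@H]1c2ccc(OCc3ccccc3)cc2O[C@@H]1c1ccc(OCc2ccccc2)cc1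
F2 | step 8 | 3-O-acetyl-7,4'-di-O-benzyl-epiguibourtinidol, (2R,3R)-7-(benzyloxy)-2-[4-(benzyloxy)phenyl]chroman-3-yl acetate | O(Cc1ccccc1)c1ccc([C@H]2Oc3cc(OCc4ccccc4)ccc3C[C@H]2OC(C)=O)cc1
F3 | step 8 | 3-O-acetyl-7,4'-di-O-benzyl-4β-(2-ethoxyethoxy)epiguibourtinidol | O(Cc1ccccc1)c1ccc([C@H]2Oc3cc(OCc4ccccc4)ccc3[C@H](OCCOCC)[C@H]2OC(C)=O)cc1
F4 | step 6 | [(2S,3R)-6-(benzyloxy)-2-[4-(benzyloxy)phenyl]-2,3-dihydrobenzofuran-3-yl](ethoxy)methyl acetate (acetal epimers) | CCOC(OC(C)=O)[C@@H]1c2ccc(OCc3ccccc3)cc2O[C@@H]1c1ccc(OCc2ccccc2)cc1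
F5 | step 3 | ethyl 2-[4-(benzyloxy)-2-{[4-(benzyloxy)benzyl]oxy}phenyl]acetate | CCOC(=O)Cc1ccc(OCc2ccccc2)cc1OCc1ccc(OCc2ccccc2)cc1
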